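**Plan**
- Retrosynthesis: the carbocyclic 2‑acyl‑4,4‑dimethyl trione ring is cut at two ring C–C bonds. One runs from the ring carbon bearing the ArCH2 bridge to the carbonyl next to CMe2; the other runs from the isobutyryl‑bearing ring carbon to the carbonyl on the other side.
- Both cuts are Claisen disconnections whose leaving groups are atoms of the target. The phenolic oxygen ortho to the CH2 bridge gives a chroman‑2‑one (O–C(=O)–C–CH2–aryl, compound 7), and the isobutyryl oxygen gives the enol lactone 3,3‑dimethyl‑6‑isopropylpyran‑2,4‑dione (12). This 1,5 oxygen–carbonyl relationship on each side of the ring makes the event possible.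
- Forward, aryl part: bought benzophenone ring → propiolate ester at the para oxygen → pyranone ring of coumarin 4 by gold‑catalysed hydroarylation → dihydrocoumarin 5 → prenyl ether 7. In parallel: acyclic dioxo ester 11 → pyrandione 12.
- Last ring: the enolate of 7 opens 12 by C‑acylation and the freed diketonate closes onto the aryl lactone (2 + 4 ring carbons). This copies the Claisen closure of the tetraketide chain in acylphloroglucinol biosynthesis, fixes the methylene bridge and frees the phenol.
- Regiochemistry comes from the symmetry of 1 and from the lactone tether. The target has no stereocentre and no stereogenic double bond, so no stereochemistry has to be set.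

Key step: step 7

Assumption: the trione ring of the target is written as the enol tautomer of the given SMILES, which equilibrates freely with its other enol forms; compounds 1, 2, 6, 8 and 9 are taken as catalogue chemicals.

**Step 1**
Reactants: 1 2,4,6-trihydroxybenzophenone; 2 propiolic acid
Product: 3 4-benzoyl-3,5-dihydroxyphenyl prop-2-ynoate
Conditions: DCC (1.0 equiv), DMAP (2 mol %), THF, −20 → 0 °C
Reagents that add atoms: none
Why: Steglich-type carbodiimide esterification; the 4-hydroxyl, para to the benzoyl group, is the most acidic phenol and the only one neither hydrogen-bonded to nor flanked by the ketone, so one equivalent of activated acid should acylate it selectively, as in the usual selective 4-O-functionalization of 2,4,6-trihydroxyaryl ketones.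

**Step 2**
Reactants: 3 4-benzoyl-3,5-dihydroxyphenyl prop-2-ynoate
Product: 4 6-benzoyl-5,7-dihydroxy-2H-chromen-2-one
Conditions: Ph3PAuCl (5 mol %), AgOSO2CF3 (5 mol %), ClCH2CH2Cl, 23 → 50 °C
Reagents that add atoms: none
Why: Gold-catalysed intramolecular hydroarylation of an aryl alkynoate (6-endo-dig attack of the ring carbon ortho to the ester oxygen on the alkyne activated by cationic monovalent gold, then protodeauration), a standard coumarin synthesis; the two ortho carbons are equivalent by symmetry and the ester oxygen is already fixed, so only the 6-benzoyl isomer can form.

**Step 3**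
Reactants: 4 6-benzoyl-5,7-dihydroxy-2H-chromen-2-one
Product: 5 6-benzoyl-5,7-dihydroxy-3,4-dihydro-2H-chromen-2-one
Conditions: H2 (1 atm), Pd/C (10 wt % Pd), EtOAc/AcOH, 23 °C
Reagents that add atoms: none
Why: Heterogeneous hydrogenation of the coumarin C3–C4 double bond to the dihydrocoumarin; the diaryl ketone, deactivated as a vinylogous acid by its two ortho hydroxyls, and the aryl lactone are expected to survive at this pressure.

**Step 4**
Reactants: 5 6-benzoyl-5,7-dihydroxy-3,4-dihydro-2H-chromen-2-one; 6 1-bromo-3-methylbut-2-ene
Product: 7 6-benzoyl-5-hydroxy-7-(3-methylbut-2-enyloxy)-3,4-dihydro-2H-chromen-2-one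
Conditions: K2CO3 (1.05 equiv), dry acetone, 23 °C
Reagents that add atoms: none
Why: Williamson etherification (SN2 at the primary allylic bromide); the 5-hydroxyl is held in the hydrogen-bond chelate with the benzoyl carbonyl by the buttressing C4 methylene, the third phenolic oxygen is masked as the lactone, and the unhindered 7-hydroxyl next to H-8 should be the one that is deprotonated and alkylated.

**Step 5**
Reactants: 8 methyl 2,2-dimethyl-3-oxobutanoate; 9 2-methylpropanoyl chloride
Product: 11 methyl 2,2,6-trimethyl-3,5-dioxoheptanoate, via lithium enolate 10 (not isolated)
Conditions: LiN(SiMe3)2 (2.2 equiv), THF, −78 °C; then 9 (1.0 equiv), −78 → 0 °C; 1 M HCl work-up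
Reagents that add atoms: none
Why: C-acylation of a ketone lithium enolate by an acid chloride (crossed Claisen-type synthesis of a 1,3-diketone); 8 can enolize only at its acetyl methyl group, and the second equivalent of base converts the more acidic diketone into its enolate as it forms, which should suppress proton exchange and double acylation.

**Step 6**
Reactants: 11 methyl 2,2,6-trimethyl-3,5-dioxoheptanoate
Product: 12 3,3-dimethyl-6-(propan-2-yl)-2H-pyran-2,4(3H)-dione
Conditions: (±)-camphor-10-sulfonic acid (5 mol %), toluene, reflux, 5 Å molecular sieves in a Soxhlet thimble (removal of MeOH)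
Reagents that add atoms: none
Why: Acid-catalysed enol lactonization of a 3,5-dioxo ester (the classical closure to pyran-2,4-diones): the enol oxygen of the isobutyryl ketone attacks the ester carbonyl in a 6-exo-trig transesterification that is helped by the gem-dimethyl group and driven by removal of methanol, and carbon acylation does not compete under acid.

**Step 7**
Reactants: 7 6-benzoyl-5-hydroxy-7-(3-methylbut-2-enyloxy)-3,4-dihydro-2H-chromen-2-one; 12 3,3-dimethyl-6-(propan-2-yl)-2H-pyran-2,4(3H)-dione
Product: 15 sarothralin, via dilithium enolate 13 (not isolated), via acyclic tricarbonyl lactone 14 (not isolated)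
Conditions: LiN(SiMe3)2 (3.1 equiv), THF, −78 °C; then 12 (1.1 equiv), −78 → −40 °C; then AcOH (1.0 equiv), −40 → 23 °C; 1 M HCl work-up
Reagents that add atoms: none
Why: Proposed new method: the C3 lithium enolate 13 should add to the lactone carbonyl C2 of 12, a vinylogous carboxylic anhydride, and the adduct should collapse with opening of the pyran ring and loss of an internal β-diketone enolate to give 14 (kept fully deprotonated by the third equivalent of base so that it cannot quench 13); after one equivalent of AcOH has put the hydrogen back on C3, the diketonate carbon attacks the aryl lactone carbonyl and the phenoxide leaves, so that both leaving groups remain in the product as the isobutyryl enol oxygen and the free phenol. The closest known reaction types are the alkoxide-induced conversion of 6-(2-oxoalkyl)pyran-2-ones into acylphloroglucinols by ring opening and Claisen reclosure (the closure mode of the tetraketide in acylphloroglucinol biosynthesis), the C-acylation of ester enolates by anhydrides or enol esters, and the Baker–Venkataraman and Dieckmann transfers of an aryl ester acyl group to an enolate carbon. The carbocycle closes by a 6-(enolexo)-exo-trig Dieckmann condensation on the lactone carbonyl. No stereocentre is formed, since the new ring carbons end as enol, carbonyl or CMe2 carbons. The step needs attack at C2 of 12 in preference to conjugate attack at C6, addition to the C4 ketone or removal of the isopropyl methine hydrogen: C2 is the anhydride-like and most electrophilic acyl carbon for a hard lithium enolate at −78 °C, C6 is an oxygen-substituted β-carbon shielded by the isopropyl group, and the methine C–H lies in the plane of the enone (allylic strain) and should be slow to ionise. It also needs C- over O-acylation in the ring closure, which is secured thermodynamically because enol ester isomers are reopened by the phenoxide present whereas the C-acylated trione is trapped as its highly stabilised triketone enolate.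

**Compound list**
1 | 2,4,6-trihydroxybenzophenone | O=C(c1ccccc1)c1c(O)cc(O)cc1O | starting material
2 | propiolic acid (prop-2-ynoic acid) | C#CC(=O)O | starting material
3 | 4-benzoyl-3,5-dihydroxyphenyl prop-2-ynoate | C#CC(=O)Oc1cc(O)c(C(=O)c2ccccc2)c(O)c1 | intermediate
4 | 6-benzoyl-5,7-dihydroxy-2H-chromen-2-one | O=c1ccc2c(O)c(C(=O)c3ccccc3)c(O)cc2o1 | intermediate
5 | 6-benzoyl-5,7-dihydroxy-3,4-dihydro-2H-chromen-2-one | O=C1CCc2c(O)c(C(=O)c3ccccc3)c(O)cc2O1 | intermediate
6 | 1-bromo-3-methylbut-2-ene (prenyl bromide) | CC(C)=CCBr | starting material
7 | 6-benzoyl-5-hydroxy-7-(3-methylbut-2-enyloxy)-3,4-dihydro-2H-chromen-2-one | O=C1CCc2c(O)c(C(=O)c3ccccc3)c(OCC=C(C)C)cc2O1 | intermediate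
8 | methyl 2,2-dimethyl-3-oxobutanoate | COC(=O)C(C)(C)C(C)=O | starting material
9 | 2-methylpropanoyl chloride | CC(C)C(Cl)=O | starting material
10 | lithium enolate of 8 (lithium 4-methoxy-3,3-dimethyl-4-oxobut-1-en-2-olate) | [Li+].[O-]C(=C)C(C)(C)C(=O)OC | intermediate
11 | methyl 2,2,6-trimethyl-3,5-dioxoheptanoate | COC(=O)C(C)(C)C(=O)CC(=O)C(C)C | intermediate
12 | 3,3-dimethyl-6-(propan-2-yl)-2H-pyran-2,4(3H)-dione | CC(C)C1=CC(=O)C(C)(C)C(=O)O1 | intermediate
13 | dilithium 5-phenoxide C3-enolate of 7 | [Li+].[Li+].[O-]C1=CCc2c([O-])c(C(=O)c3ccccc3)c(OCC=C(C)C)cc2O1 | intermediate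
14 | 6-benzoyl-5-hydroxy-7-(3-methylbut-2-enyloxy)-3-(2,2,6-trimethyl-3,5-dioxoheptanoyl)-3,4-dihydro-2H-chromen-2-one (racemic, labile C3; present as its lithium salt) | CC(C)C(=O)CC(=O)C(C)(C)C(=O)C1Cc2c(O)c(C(=O)c3ccccc3)c(OCC=C(C)C)cc2OC1=O | intermediate
15 | sarothralin | CC(C)=CCOc1cc(O)c(CC2=C(O)C(C)(C)C(=O)C(C(=O)C(C)C)=C2O)c(O)c1C(=O)c1ccccc1 | target

**Count**
Total steps: 7. Longest linear sequence: 5 steps (steps 1, 2, 3, 4 and 7); steps 5 and 6 form the second branch.

**Steps most likely to fail**

Step 7. The enolate may act as a base toward the isopropyl methine of 12, or add at C6 or C4, instead of acylating at C2. The open-chain polyanion may also stall before ring closure, or excess acylating agent may esterify the phenoxides. The fallback uses known chemistry and keeps the carbocycle as the last ring closed; it sets out from 7 and comes back at 15. The lactone of 7 is opened by Claisen condensation with an excess of the kinetic lithium enolate of 3-methylbutan-2-one (LiN(CHMe2)2, THF, −78 → 0 °C) to give the open-chain β-diketone 7-[3-benzoyl-2,6-dihydroxy-4-(3-methylbut-2-enyloxy)phenyl]-2-methylheptane-3,5-dione F1. F1 is then converted with LiN(CHMe2)2 (about 4.5 equiv) into its bis-phenoxide diketone dianion, which is acylated at the terminal methylene next to the ArCH2 group by dimethyl 2,2-dimethylpropanedioate. The resulting keto ester should close in the same flask by Dieckmann condensation of the central diketone carbon onto the second ester, giving 15 after acidification. Terminal acylation of 1,3-diketone dianions by esters and Claisen closure to 2-acylcyclohexane-1,3,5-triones are both established polyketide-type reactions.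

Step 6. The lactonization is an equilibrium that has to be pulled by methanol removal, and the product is a vinylogous anhydride that can reopen with traces of methanol or water during isolation. The fallback sets out from 11 and comes back at 12. The ester is saponified with LiOH in THF/H2O (the diketone is present as its enolate, which shields the 3-ketone from retro-Claisen attack) and acidified to 2,2,6-trimethyl-3,5-dioxoheptanoic acid F2. F2 is cyclodehydrated with (CF3CO)2O in CH2Cl2 at 0 °C through the mixed anhydride, the usual closure of 3,5-dioxo acids to pyran-2,4-diones, with non-aqueous isolation.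

Step 4. Alkylation may be poorly selective between the two phenols flanking the benzoyl group, over-alkylation may occur, and the aryl lactone may be opened by carbonate and adventitious water. The fallback sets out from 4 and comes back at 7. The etherification is moved to the planar coumarin, where the 7-hydroxyl is the vinylogous acid para to the pyranone ring carbon and free of peri strain: K2CO3 and 6 in acetone should give 6-benzoyl-5-hydroxy-7-(3-methylbut-2-enyloxy)-2H-chromen-2-one F3. The conjugated cis-disubstituted C3–C4 double bond of F3 is then hydrogenated with H2 and RhCl(PPh3)3 in benzene/EtOH, which should leave the trisubstituted prenyl double bond, the lactone and the ketone untouched and deliver 7.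

Further compounds
F1 | step 7 | 7-[3-benzoyl-2,6-dihydroxy-4-(3-methylbut-2-enyloxy)phenyl]-2-methylheptane-3,5-dione | CC(C)C(=O)CC(=O)CCc1c(O)cc(OCC=C(C)C)c(C(=O)c2ccccc2)c1O
F2 | step 6 | 2,2,6-trimethyl-3,5-dioxoheptanoic acid | CC(C)C(=O)CC(=O)C(C)(C)C(=O)O
F3 | step 4 | 6-benzoyl-5-hydroxy-7-(3-methylbut-2-enyloxy)-2H-chromen-2-one | O=c1ccc2c(O)c(C(=O)c3ccccc3)c(OCC=C(C)C)cc2o1
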